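**Working numbering (used throughout).** Ring A: C1(=O)–C2=C3–C4–C13–C12. Ring B: C4–C5–C6–C7–C8–C13. Ring C: C8–C9–C10–C11(OH)–C12–C13. Ring D: C6–C7–C14–C15–C19. Ring E: C15–C16(=O)–C17=C18–C19(OH). C14 is the spiro carbon of the naphtho[1,8-de][1,3]dioxine. In this numbering the target is (15S,19R).

## The problem

The target is a 9-hydroxyphenalenone (rings A–C) fused along C6–C7 to a cis-bicyclo[3.3.0]octenone (rings D, E) whose benzylic carbon C14 is ketalised by naphthalene-1,8-diol. There are two stereocentres, C15 and C19; a 5/5 fusion can only be cis, so C15 follows from C19 and the real task is the absolute configuration of the tertiary carbinol C19. The ketal is the awkward group. C14 lies 1,3 to the C16 ketone, so a free C14 ketone would be a β-diketone that cannot be ketalised cleanly; a ketal made early brings in an electron-rich naphthalene that rules out later Friedel–Crafts chemistry; and any carbonyl on C7 deactivates C4, the peri carbon through which ring A would have to be closed. The product is fragile: O19 is β to the C16 ketone (retro-aldol would open both five-membered rings), the ketal oxygens are β to the same ketone (E1cB), and the enone is a Michael acceptor, so the last steps must avoid strong base and heat.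

The feature that opens the problem is that both oxygens on C14 are aryl oxygens of one diol. Detached from C15, C14 is at the carboxylic acid level, and its cation, a 2-aryl-naphtho[1,8-de][1,3]dioxin-2-ylium ion, can be attacked only at C14. O19 sits so that O19–C19–C6–C7–C14 is a five-membered ring (a spiro ortho ester); replacing O19 in that ring by C15, the only enolisable carbon of the C16 ketone (C17 is vinylic, C19 quaternary), gives ring D. A second feature is the tautomeric C2v symmetry of the 9-hydroxyphenalenone chelate (axis through C12, C13 and C6), which makes C5 and C7 equivalent.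

## Retrosynthesis

**18 ⇒ 16 ⇒ 15 (cut C14–C15).** The C14–C15 bond is replaced first by a C14–O19 bond (spiro ortho ester 16) and then by C14–H and O19–H (acetal 15). Cutting C6–C19 or C15–C19 instead would leave a ketal next to a 1,3-dicarbonyl or demand an eight-membered ring. This cut leaves C14 as the naphthalenediol acetal of an ordinary aryl aldehyde and turns the ketalisation problem into a C–H oxidation. 15 has no ring D, no spiroketal and one stereocentre. The forward step must oxidise only the acetal C–H and then make C15, not oxygen, the final partner of C14.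

**15 ⇒ 14 (cut C15–C19).** Ring E is the aldol adduct of the cis-enedione 14: the methyl ketone carbon C15 adds to the aryl ketone C19. This is the only stereocentre-forming event that needs outside control, and water cannot be lost afterwards because that would give a cyclopentadienone. The forward reaction must be enantioselective.

**14 ⇒ 12 (C16=O, C19=O, Z-C17=C18 from a furan).** The cis-enedione is the oxidatively opened form of the 2-aryl-5-methylfuran 12. The furan carbons become C16–C19, the methyl group becomes C15, and the Z geometry comes from the ring. The forward step is a singlet-oxygen dearomatisation.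

**12 ⇒ 10 + 11 (cut C6–C19).** The aryl–furan bond is made by Suzuki–Miyaura coupling of triflate 10 with the commercial boronate 11. This needs no aryl-lithium, so the phenalenone carbonyl and the free 9-OH need no protection.

**10 ⇒ 9 ⇒ 7 + 8.** The triflate comes from the phenol and the acetal from aldehyde 7 and naphthalene-1,8-diol 8. The phenol at C6 thus serves twice: it first directs the formyl group (C14) to its ortho carbon and then becomes the leaving group, so a salicylaldehyde stands in for an ortho-halo benzaldehyde.

**7 ⇒ 6 ⇒ 5 ⇒ 1 + 2.** The formyl group is introduced ortho to the phenol of 5; ring A is closed first of all, by acylation and peri-alkylation of the symmetric 2,6-dimethoxynaphthalene 1 with 3-chloropropanoyl chloride 2, while no deactivating group is yet on the other ring. Dehydrogenation to the phenalenone (6 → 7) is done before the electron-rich diol arrives. The symmetry of 1 and the tautomeric symmetry of 7 remove all regiochemical questions.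

## Roads not taken

**Alternative 1: ketalise first, annulate later (the obvious route).** Cut the C14–O bonds first, then ring E bond by bond, and ring A last. The benz[e]indanone A1 would be ketalised with 8 under acid to A2, C19 oxidised to the keto ketal A3, and ring E added by aldol with acrolein at C15, vinyl addition at C19, ring-closing metathesis and oxidation. The chosen plan is better because ring E costs one step from a furan instead of about five. The achiral ketone A3 also offers no good handle for setting C15 and C19 absolutely. Ring A would have to be closed by electrophilic chemistry in the presence of the naphthodioxine (which would be attacked at its 4-position) and of the hydroxy enone, and on a ring whose peri carbon C4 is deactivated by C14.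

**Alternative 2: desymmetrising aryl addition to a cyclopentenedione.** Cut C6–C19. C16 and C19 are the two carbonyl carbons of a 2-substituted cyclopent-4-ene-1,3-dione, so the prochiral bromide A4 could be closed by an enantioselective Ni- or Pd-catalysed intramolecular addition of the aryl halide to one of two enantiotopic carbonyls. The hidden symmetry is attractive, but in A4 the C15–H is flanked by two carbonyls with the ketal oxygens β to both, so ring-opening by E1cB elimination should be fast and favoured. The enedione would also be reduced by the stoichiometric reductant, and no short access to A4 is apparent.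

**Alternative 3: transannular aldol across an eight-membered ring.** Cut C15–C19 in the ring C6–C7–C14–C15–C16–C17–C18–C19. The achiral benzo-fused cyclooctenedione A5 would be stitched by an amine-catalysed transannular aldol, a reaction type with good precedent in the saturated series, setting both stereocentres at once. The difficulty is A5 itself. Closing the eight-membered ring at C14–C15 competes with capture of an electrophilic C14 by the C19 carbonyl oxygen, which is only five atoms away, and a metathesis route to A5 adds four or more steps. The chosen plan makes the same two bonds in the opposite order (C15–C19, then C14–C15), each through a five-membered transition state, and uses that oxygen capture on purpose.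

Key step: step 9

Assumption: the sense of induction of the amine catalyst in step 8 cannot be fixed on paper; the route is written for the antipode that gives (S)-15, taken here to be (2S,4R)-4-fluoroproline.

## Route

Step 1
Reactants: 1 2,6-dimethoxynaphthalene; 2 3-chloropropanoyl chloride
Product: 5 5,9-dihydroxy-2,3-dihydro-1H-phenalen-1-one, via chloro ketone 3 (not isolated), via dimethyl ether 4 (not isolated)
Conditions: AlCl3 (5 equiv), PhCl, 0 °C, then 120 °C; aq. HCl
Reagents that add atoms: none
Why: Friedel–Crafts acylation goes to C1 of 1 (α and ortho to OMe; the two such positions are equivalent by symmetry), the β-chloro ketone then alkylates the peri carbon because the ortho carbon is blocked (intramolecular Friedel–Crafts alkylation, as in the 3-chloropropanoyl route to hydroxyindanones), and hot AlCl3 cleaves both methyl ethers.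

Step 2
Reactants: 5 5,9-dihydroxy-2,3-dihydro-1H-phenalen-1-one
Product: 6 5,9-dihydroxy-1-oxo-2,3-dihydro-1H-phenalene-6-carbaldehyde
Conditions: MgCl2, Et3N, (CH2O)n, MeCN, reflux; aq. HCl
Reagents that add atoms: formaldehyde (from paraformaldehyde), C=O
Why: Casnati–Skattebøl ortho-formylation: the magnesium naphtholate at O5 delivers formaldehyde to its α-ortho carbon C6 and a second formaldehyde takes up the hydride, while the chelated 9-OH on the acyl-bearing ring activates far less; attack at C4 instead would still converge, since after step 3 the two isomers are tautomers.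

Step 3
Reactants: 6 5,9-dihydroxy-1-oxo-2,3-dihydro-1H-phenalene-6-carbaldehyde
Product: 7 5,9-dihydroxy-1-oxo-1H-phenalene-6-carbaldehyde
Conditions: DDQ, 1,4-dioxane, 80 °C
Reagents that add atoms: none
Why: Quinone dehydrogenation of the 2,3-dihydrophenalenone (hydride abstraction from the benzylic C3–H of the enol), driven by formation of the hydroxyphenalenone chelate; it is placed here because no electron-rich naphthalenediol is yet present.

Step 4
Reactants: 7 5,9-dihydroxy-1-oxo-1H-phenalene-6-carbaldehyde; 8 naphthalene-1,8-diol
Product: 9 5,9-dihydroxy-6-(naphtho[1,8-de][1,3]dioxin-2-yl)-1H-phenalen-1-one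
Conditions: TsOH·H2O (cat.), toluene/1,4-dioxane, reflux, Dean–Stark, under argon
Reagents that add atoms: none
Why: Acid-catalysed acetalisation of an aromatic aldehyde with the peri-diol gives the six-membered naphthodioxine; the phenalenone carbonyl is a vinylogous acid carbonyl and should not ketalise.

Step 5
Reactants: 9 5,9-dihydroxy-6-(naphtho[1,8-de][1,3]dioxin-2-yl)-1H-phenalen-1-one
Product: 10 9-hydroxy-6-(naphtho[1,8-de][1,3]dioxin-2-yl)-1-oxo-1H-phenalen-5-yl trifluoromethanesulfonate
Conditions: PhNTf2 (1.05 equiv), K2CO3, DMF, 0 °C to rt
Reagents that add atoms: N-phenylbis(trifluoromethanesulfonimide), FC(F)(F)S(=O)(=O)N(c1ccccc1)S(=O)(=O)C(F)(F)F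
Why: Aryl triflate formation; O5 is an ordinary naphtholate, whereas O9 is held in the strong chelate of the 9-hydroxyphenalenone and its anion is delocalised and poorly nucleophilic, so one equivalent of reagent should take O5.

Step 6
Reactants: 10 9-hydroxy-6-(naphtho[1,8-de][1,3]dioxin-2-yl)-1-oxo-1H-phenalen-5-yl trifluoromethanesulfonate; 11 4,4,5,5-tetramethyl-2-(5-methylfuran-2-yl)-1,3,2-dioxaborolane
Product: 12 9-hydroxy-5-(5-methylfuran-2-yl)-6-(naphtho[1,8-de][1,3]dioxin-2-yl)-1H-phenalen-1-one
Conditions: Pd(OAc)2 (cat.), SPhos, K3PO4, toluene/H2O, 80 °C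
Reagents that add atoms: none
Why: Suzuki–Miyaura coupling of an ortho-substituted, electron-poor aryl triflate with a 2-furyl boronate under a dialkylbiarylphosphine ligand; ketone, free phenol and acetal are inert to it.

Step 7
Reactants: 12 9-hydroxy-5-(5-methylfuran-2-yl)-6-(naphtho[1,8-de][1,3]dioxin-2-yl)-1H-phenalen-1-one
Product: 14 (Z)-1-[9-hydroxy-6-(naphtho[1,8-de][1,3]dioxin-2-yl)-1-oxo-1H-phenalen-5-yl]pent-2-ene-1,4-dione, via furan endoperoxide 13 (not isolated)
Conditions: O2, visible light, tetraphenylporphyrin (cat.), CH2Cl2, −78 °C; then Me2S, −78 to 0 °C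
Reagents that add atoms: dioxygen, O=O
Why: [4+2] addition of singlet oxygen to the 2,5-disubstituted furan and reduction of the endoperoxide is the standard oxidative ring opening to a cis-enedione; the furan should react far faster than the alkoxynaphthalene, and the Z geometry is inherited from the ring.

Step 8
Reactants: 14 (Z)-1-[9-hydroxy-6-(naphtho[1,8-de][1,3]dioxin-2-yl)-1-oxo-1H-phenalen-5-yl]pent-2-ene-1,4-dione
Product: 15 9-hydroxy-5-[(1S)-1-hydroxy-4-oxocyclopent-2-en-1-yl]-6-(naphtho[1,8-de][1,3]dioxin-2-yl)-1H-phenalen-1-one
Conditions: (2S,4R)-4-fluoroproline (20 mol %), DMSO, rt, crude 14 used at once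
Reagents that add atoms: none
Why: Proposed new method: the enamine of the methyl ketone (C15=C16–N) should add to the aryl ketone C19, which the Z-alkene holds cis and the catalyst carboxylic acid activates, so that the catalyst sets C19; the closest known reactions are the proline-type transannular 5-(enolendo) aldolisation of cyclooctane-1,4-diones and the base-mediated closure of cis-enediones to 4-hydroxycyclopent-2-enones. Water cannot be eliminated, since that would give a cyclopentadienone.

Step 9
Reactants: 15 9-hydroxy-5-[(1S)-1-hydroxy-4-oxocyclopent-2-en-1-yl]-6-(naphtho[1,8-de][1,3]dioxin-2-yl)-1H-phenalen-1-one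
Product: 18 Spiropreussione B, (15S,19R) in the working numbering, via spiro ortho ester 16 (not isolated), via bis-silyl ether 17 (not isolated)
Conditions: (i) divided cell, RVC anode, Pt cathode, (4-BrC6H4)3N (10 mol %), 2,6-lutidine, Bu4NBF4, CH2Cl2/MeCN, 0 °C, 2.2 F/mol; (ii) TMSOTf, iPr2NEt, CH2Cl2, −78 to −20 °C; (iii) aq. NaHCO3, then citric acid, MeOH/H2O
Reagents that add atoms: none
Why: Proposed new method: mediated anodic oxidation should take an electron from the naphthodioxine π-system, the most electron-rich part of 15 (hydroxyphenalenone and enone are electron-poor); loss of the acetal proton at C14 and of a second electron gives the 2-aryl-naphtho[1,8-de][1,3]dioxin-2-ylium ion, which O19 captures (5-exo) to give the spiro ortho ester 16. TMSOTf then re-opens the C14–O19 bond to the same cation, while TMSOTf/iPr2NEt convert the C16 ketone into its silyl dienol ether, which can form only toward C15; C15 attacks C14 in a 5-(enolexo)-exo-trig closure that makes ring D and the spiroketal carbon together. The closest known reactions are the anodic 2-alkoxylation of 1,3-benzodioxoles to ortho esters for the first stage and the Lewis acid-mediated coupling of silyl enol ethers with ortho esters to β-keto ketals (Mukaiyama type) for the second. C15 is set by C19: the tether C19–C6–C7–C14 reaches only the face of ring E that carries the aryl group, so the fusion is cis and (S)-C19 of 15 becomes (15S,19R)-18 (the descriptor at C19 changes only because C15 gains priority). The step needs site-selective oxidation, which the electron-rich dioxine and the doubly oxygen-activated C14–H should secure, and C- rather than O-capture of the cation; O-capture only regenerates 16, whereas C–C bond formation is irreversible, and because both ketal oxygens are aryl oxygens the cation cannot be opened at carbon. Ionisation at C19 is not expected, since that cation would be a cyclopentadienyl-type cation.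

## Compound list

1 | 2,6-dimethoxynaphthalene | COc1ccc2cc(OC)ccc2c1 | starting material
2 | 3-chloropropanoyl chloride | ClCCC(=O)Cl | starting material
3 | 3-chloro-1-(2,6-dimethoxynaphthalen-1-yl)propan-1-one | COc1ccc2cc(OC)ccc2c1C(=O)CCCl | intermediate
4 | 5,9-dimethoxy-2,3-dihydro-1H-phenalen-1-one | O=C1CCc2cc(OC)cc3ccc(OC)c1c23 | intermediate
5 | 5,9-dihydroxy-2,3-dihydro-1H-phenalen-1-one | O=C1CCc2cc(O)cc3ccc(O)c1c23 | intermediate
6 | 5,9-dihydroxy-1-oxo-2,3-dihydro-1H-phenalene-6-carbaldehyde | O=C1CCc2cc(O)c(C=O)c3ccc(O)c1c23 | intermediate
7 | 5,9-dihydroxy-1-oxo-1H-phenalene-6-carbaldehyde | O=C1C=Cc2cc(O)c(C=O)c3ccc(O)c1c23 | intermediate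
8 | naphthalene-1,8-diol | Oc1cccc2cccc(O)c12 | starting material
9 | 5,9-dihydroxy-6-(naphtho[1,8-de][1,3]dioxin-2-yl)-1H-phenalen-1-one | O=C1C=Cc2cc(O)c(C4Oc5cccc6cccc(O4)c56)c3ccc(O)c1c23 | intermediate
10 | 9-hydroxy-6-(naphtho[1,8-de][1,3]dioxin-2-yl)-1-oxo-1H-phenalen-5-yl trifluoromethanesulfonate | O=C1C=Cc2cc(OS(=O)(=O)C(F)(F)F)c(C4Oc5cccc6cccc(O4)c56)c3ccc(O)c1c23 | intermediate
11 | 4,4,5,5-tetramethyl-2-(5-methylfuran-2-yl)-1,3,2-dioxaborolane | Cc1ccc(o1)B1OC(C)(C)C(C)(C)O1 | starting material
12 | 9-hydroxy-5-(5-methylfuran-2-yl)-6-(naphtho[1,8-de][1,3]dioxin-2-yl)-1H-phenalen-1-one | O=C1C=Cc2cc(-c7ccc(C)o7)c(C4Oc5cccc6cccc(O4)c56)c3ccc(O)c1c23 | intermediate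
13 | 9-hydroxy-5-(4-methyl-2,3,7-trioxabicyclo[2.2.1]hept-5-en-1-yl)-6-(naphtho[1,8-de][1,3]dioxin-2-yl)-1H-phenalen-1-one | O=C1C=Cc2cc(C78C=CC(C)(O7)OO8)c(C4Oc5cccc6cccc(O4)c56)c3ccc(O)c1c23 | intermediate
14 | (Z)-1-[9-hydroxy-6-(naphtho[1,8-de][1,3]dioxin-2-yl)-1-oxo-1H-phenalen-5-yl]pent-2-ene-1,4-dione | O=C1C=Cc2cc(C(=O)/C=C\C(C)=O)c(C4Oc5cccc6cccc(O4)c56)c3ccc(O)c1c23 | intermediate
15 | 9-hydroxy-5-[(1S)-1-hydroxy-4-oxocyclopent-2-en-1-yl]-6-(naphtho[1,8-de][1,3]dioxin-2-yl)-1H-phenalen-1-one | O=C1C=Cc2cc([C@@]7(O)C=CC(=O)C7)c(C4Oc5cccc6cccc(O4)c56)c3ccc(O)c1c23 | intermediate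
16 | spiro ortho ester: 15 with C14 bonded to O19 in place of H (five-membered ring O19–C19–C6–C7–C14), C19 (S) spiro to the 4-oxocyclopent-2-ene, C14 spiro to the naphthodioxine | O=C1C=Cc2cc3c(c4ccc(O)c1c24)C1(Oc2cccc4cccc(O1)c24)O[C@@]35C=CC(=O)C5 | intermediate
17 | 11,19-bis(trimethylsilyl) ether of 18 | O=C1C=Cc2cc3c(c4ccc(O[Si](C)(C)C)c1c24)C1(Oc2cccc4cccc(c24)O1)[C@@H]1C(=O)C=C[C@]31O[Si](C)(C)C | intermediate
18 | Spiropreussione B, (15S,19R) | O=C1C=Cc2cc3c(c4ccc(O)c1c24)C1(Oc2cccc4cccc(c24)O1)[C@@H]1C(=O)C=C[C@]31O | target

## Step count and least certain steps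

Total steps: 9. Longest linear sequence: 9 steps (1 to 18); 2, 8 and 11 enter as commercial building blocks.

**Step 9 (key step, proposed new method).** Two things are most likely to go wrong. The naphthodioxine radical cation may couple through its 4-position before the acetal proton is lost. In the second stage, re-capture of the cation by O19 may outrun enol silane formation, leading to slow decomposition of the silylated hydroxy enone. Fallback with known reaction types, from 15 to 18: aerobic N-hydroxyphthalimide/cobalt-catalysed oxidation of the acetal C–H (acetal to ester), after which the C19 hydroxyl displaces the naphthyl ester, should give the spiro lactone F1. LiHMDS (3 equiv, THF, −78 °C) then effects the phthalide-to-1,3-diketone acyl transfer (C15 enolate onto the lactone carbonyl) to the triketo alcohol F2. Acid-catalysed ketalisation of the aryl ketone C14 of F2 with 8 (TsOH, toluene) returns to the route at 18. This path is less attractive because the alkoxide of F2 can undergo retro-aldol opening.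

**Step 8 (proposed new method).** Poor facial selectivity, reversible conjugate addition of the amine to the enedione, or Z-to-E isomerisation of 14 before cyclisation may occur. Fallback, from 14 to 15: cyclisation with Et3N (the known racemic closure of cis-enediones) gives 15 together with its enantiomer, the (R)-hydroxy enone F3. The two are separated by preparative chromatography on a chiral stationary phase, and the route is rejoined at 15.

**Step 1.** Once the chelated methyl ether is cleaved, O-alkylation of the new phenol by the β-chloro ketone (chromanone formation) may compete with peri C-alkylation, and the aryl vinyl ketone may polymerise. Fallback, from 1 to 7: acylation, peri-cyclisation and loss of benzene with cinnamoyl chloride/AlCl3 gives 9-hydroxy-5-methoxy-1H-phenalen-1-one F4. BBr3 then gives 5,9-dihydroxy-1H-phenalen-1-one F5, whose two ortho carbons are tautomerically equivalent. Magnesium-mediated ortho-formylation of F5 rejoins the route at 7.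

**Step 5.** Site selectivity may be lost, with triflation at O9 as well as O5. Fallback, from 9 to 10: excess Tf2O/pyridine gives the bis-triflate F6. Its 9-triflate is a vinylogous acyl triflate and should be removed selectively by addition–elimination with aq. NaHCO3/MeOH, returning to 10.

## Further compounds

F1 | step 9 | spiro lactone: C14 as lactone carbonyl bonded to O19, C19 (S) spiro to 4-oxocyclopent-2-ene, fused to the 9-hydroxyphenalenone | O=C1C=Cc2cc3c(c4ccc(O)c1c24)C(=O)O[C@@]35C=CC(=O)C5
F2 | step 9 | triketo alcohol: 18 with a ketone at C14 in place of the ketal | O=C1C=Cc2cc3c(c4ccc(O)c1c24)C(=O)[C@@H]1C(=O)C=C[C@]31O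
F3 | step 8 | 9-hydroxy-5-[(1R)-1-hydroxy-4-oxocyclopent-2-en-1-yl]-6-(naphtho[1,8-de][1,3]dioxin-2-yl)-1H-phenalen-1-one | O=C1C=Cc2cc([C@]7(O)C=CC(=O)C7)c(C4Oc5cccc6cccc(O4)c56)c3ccc(O)c1c23
F4 | step 1 | 9-hydroxy-5-methoxy-1H-phenalen-1-one | O=C1C=Cc2cc(OC)cc3ccc(O)c1c23
F5 | step 1 | 5,9-dihydroxy-1H-phenalen-1-one | O=C1C=Cc2cc(O)cc3ccc(O)c1c23
F6 | step 5 | 6-(naphtho[1,8-de][1,3]dioxin-2-yl)-1-oxo-1H-phenalene-5,9-diyl bis(trifluoromethanesulfonate) | O=C1C=Cc2cc(OS(=O)(=O)C(F)(F)F)c(C4Oc5cccc6cccc(O4)c56)c3ccc(OS(=O)(=O)C(F)(F)F)c1c23
A1 | alternative 1 | 7-methoxy-2,3-dihydro-1H-cyclopenta[a]naphthalen-1-one | COc1ccc2c(c1)ccc1CCC(=O)c12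
A2 | alternative 1 | 7-methoxy-2,3-dihydrospiro[cyclopenta[a]naphthalene-1,2'-naphtho[1,8-de][1,3]dioxine] | COc1ccc2c(c1)ccc1CCC3(Oc4cccc5cccc(O3)c45)c12
A3 | alternative 1 | 7-methoxyspiro[cyclopenta[a]naphthalene-1,2'-naphtho[1,8-de][1,3]dioxin]-3(2H)-one | COc1ccc2c(c1)ccc1C(=O)CC3(Oc4cccc5cccc(O3)c45)c12
A4 | alternative 2 | 2-[2-(5-bromo-9-hydroxy-1-oxo-1H-phenalen-6-yl)naphtho[1,8-de][1,3]dioxin-2-yl]cyclopent-4-ene-1,3-dione | O=C1C=Cc2cc(Br)c(C4(Oc5cccc6cccc(O4)c56)C7C(=O)C=CC7=O)c3ccc(O)c1c23
A5 | alternative 3 | benzo-fused (Z)-cyclooct-2-ene-1,4-dione (ring C6–C7–C14–C15–C16–C17–C18–C19) on the 9-hydroxyphenalenone, spiro-ketalised at C14 by naphthalene-1,8-diol | O=C1C=Cc2cc3c(c4ccc(O)c1c24)C1(Oc2cccc4cccc(O1)c24)CC(=O)/C=C\C3=O
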